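Remarks: ring locants O1, O2, C3 (ketal carbon), C4, C5, C6 are used for the corresponding atoms of all open-chain compounds as well, and C1' to C16' for the C3 side chain. Compound numbers are those of the list after the steps. It is assumed that the hemiketal carbon of 12 epimerises freely by ring–chain tautomerism, so that only C6 has to be controlled before step 6. Abbreviations: TBDPS = tert-butyl(diphenyl)silyl, TBS = tert-butyl(dimethyl)silyl, CDI = 1,1'-carbonyldiimidazole, CSA = camphor-10-sulfonic acid, TBAF = tetrabutylammonium fluoride.

## Analysis of the target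

The target 21 is a monocyclic 1,2-dioxane (O1, O2, C3, C4, C5, C6). C3 is a peroxyketal carbon carrying a methoxy group and an (E)-hexadec-6-en-4-ynyl chain, and C6 is a secondary peroxy carbon carrying a CH2CO2H arm. The two stereocentres, C3 (R) and C6 (S), stand 1,4 across the ring: in the chair the C6 arm and the C3 chain are both equatorial and the methoxy group is axial, cis to the C6 arm. C3 therefore has the configuration favoured by the anomeric effect and by the equatorial placement of the larger substituent, so it can be set by equilibration once C6 is fixed. C6 has no such help and must be made as one enantiomer. The sensitive groups are the O–O bond (reductants, phosphines, low-valent metals), the ketal (acid), the β-relation between the C6 peroxy oxygen and the carboxyl group (base: E1cB opening, Kornblum–DeLaMare fragmentation at C6–H) and the conjugated enyne (electrophilic oxidants, hydrogenation). The difficulty is the enantiopure C6–O–O linkage β to a carboxyl group: substitution there invites elimination, conjugate addition gives no absolute control, and the peroxide must afterwards outlive the construction of the enyne and the unmasking of the acid. The plan rests on one feature: O1 on C6 and the ketal carbon C3 are related like the hydroxyl and the carbonyl of a γ-hydroxy ketone (C6–OH, C5, C4, C3=O), so that only the single oxygen O2 separates such a compound from the ring. That γ-hydroxy ketone is at the same time a β-hydroxy ester, the product of a dependable asymmetric hydrogenation.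

## Retrosynthetic reasoning

21 to 20. The carboxyl group is unmasked last from the methyl ester 20. A methyl ester is chosen because the ester has to pass unchanged through two methanolic steps (ketalisation and alkyne formation).

20 to 16 and 19. The C5'–C6' bond between the alkyne and the alkene is cut. The alkene cannot be present before the peroxide is made, because the electrophilic oxidant of the key step would epoxidise it. Cutting at the enyne joint gives a terminal alkyne 16 on the ring fragment and the simple (E)-alkenyl iodide 19, and the coupling has only to keep the E geometry. 19 goes back to the terminal alkyne 17 through the alkenylzirconocene 18.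

16 to 15, 14 and 13. The terminal alkyne is traced to aldehyde 15 (one-carbon homologation), this to alcohol 14 and to silyl ether 13. A silyloxy group at C4' is the one terminus that is inert both to hydrogenation and to the oxidant of the key step. Keeping it silylated through ketalisation also prevents the C4' oxygen from closing a spiroketal onto C3.

13 to 12. The C3–OMe bond is cut. Exchange at the anomeric carbon of hemiketal 12 is reversible, so the forward step needs no reagent control: the axial methoxy epimer is the thermodynamic one.

12 to 10 (through 11). O2 is taken out, cutting O1–O2 and C3–O2. Every other cut of the ring either breaks a bond to C6, so that its configuration would have to survive a substitution or addition, or requires an enantiopure hydroperoxide. This cut leaves C6–O1 intact, so C6 is simply a carbinol carbon. The gain is that ring and peroxide arise together from the hydroxy ketone 10, which carries only ordinary functional groups. The forward reaction has to turn the C3 ketone into dioxirane 11 and have the C6 hydroxyl oxygen attack it.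

10 to 9. The C6–H bond is cut: asymmetric hydrogenation of the β-keto ester 9 sets the only stereocentre that needs external control. The ester directs the catalyst to the C6 carbonyl and the C3 ketone is left alone.

9 to 5 and 6 (through 7 and 8). The bond between C6 and the ester α-carbon is cut. The keto acid 5 is activated as imidazolide 7 and condensed with the magnesium malonate 8 made from 6, with decarboxylation, under nearly neutral conditions.

5 to 3 and 4 (from 2 and 1). The C3–C1' bond is cut. The Grignard reagent 4 opens succinic anhydride 3, whose four carbons become C3, C4, C5 and C6 of the ring. 4 comes from chloride 2, the silyl ether of 1.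

## Alternatives that were turned down

Alternative 1: The disconnection is O1–C6. A C3 methoxy hydroperoxide tethered to a chiral oxetane, (2R)-2-(3-hydroperoxy-3-methoxyoct-7-ynyl)oxetane A2, would be activated by Yb(OTf)3 or Me3SiOTf. The hydroperoxy oxygen then attacks the oxetane carbon that becomes C6 with inversion (6-exo) and releases the hydroxyethyl arm, giving 2-[(3R,6S)-3-methoxy-3-(pent-4-ynyl)-1,2-dioxan-6-yl]ethanol A1.
- For it: the O–O bond is bought ready-made and the peroxide oxygen is a good nucleophile. Lewis-acid opening of oxetanes by hydroperoxides is a known intermolecular reaction type. The alkyne is present from the start, and the acid is reached by oxidation, not by saponification next to the peroxide. On precedent for the ring-forming bond and on the endgame it is stronger than the chosen plan.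
- Against it: C6 is a secondary oxetane carbon, so the opening lies between SN2 and ionisation, and any ionisation erodes enantiomeric purity. The same Lewis acid can ionise the hydroperoxy ketal of A2 itself. The chiral oxetane costs several steps from a 1,3-diol, and two oxidation-level adjustments follow the ring closure.
- Comparison: the chosen plan never breaks a bond at C6, so the configuration from the hydrogenation enters the ring untouched, and its cyclisation substrate 10 is reached in four steps. The price is an O–O bond formation without precedent.

Alternative 2: Both C–O bonds of the peroxide (C3–O2 and C6–O1) are disconnected in a [4+2] sense. Sensitised photo-oxygenation of the furan tert-butyl-[4-(furan-2-yl)butoxy]diphenylsilane A4 would give the bicyclic endoperoxide 1-[4-[tert-butyl(diphenyl)silyl]oxybutyl]-2,3,7-trioxabicyclo[2.2.1]hept-5-ene A3.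
- For it: A4 is made in one or two steps, and this cycloaddition is among the most dependable ways to close a six-membered peroxide ring. Up to the peroxide it is clearly shorter and safer than the chosen plan.
- Against it: A3 is racemic and nothing in the route controls absolute configuration. Its oxidation pattern is also wrong. C6 is an acetal carbon bridged by O7 to C3, whereas the target needs a C–C bond to the acetic acid arm at C6, a methoxy group at C3 and a saturated C4–C5 bond. After the cycloaddition the C4=C5 bond would have to be reduced without touching O–O, the O7 bridge opened at C3, and C6–O7 replaced by C6–C with stereocontrol. All this would be done on a thermally labile bicycle that in protic media tends to open at the peroxide bridge, and a resolution would still be needed.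
- Comparison: the chosen plan has the right oxidation level at every ring atom from the start and takes its enantiocontrol from catalysis. It gives up the security of the peroxide-forming event.

Alternative 3: The disconnection is C3–O2. The open-chain hydroperoxide with a C3 dimethyl ketal, methyl (3S,12E)-3-hydroperoxy-6,6-dimethoxydocos-12-en-10-ynoate A6 (released in the flask from a protected peroxide), would close in acidic alcohol by reversible ketal exchange. The product is methyl 2-[(3R,6S)-3-[(E)-hexadec-6-en-4-ynyl]-3-methoxy-1,2-dioxan-6-yl]acetate A5, identical with 20.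
- For it: the ring closure is ordinary ketal chemistry and funnels C3 to the anomeric epimer exactly as step 6 does. The whole side chain is in place before the ring exists, so no coupling or homologation is run on the dioxane. On the ring-closing event and on convergence it is stronger.
- Against it: the difficulty is moved into A6, an enantiopure secondary hydroperoxide β to an ester. Substitution of a β-sulfonyloxy ester by a peroxide nucleophile competes with E1cB elimination, and conjugate re-addition would give racemic material. The peroxide must also be carried in protected form beside an enyne.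
- Comparison: the ring–chain tautomer of 12 is the same kind of γ-hydroperoxy ketone, so both plans meet in the same manifold. They differ in how the C6–O–O linkage arises: by C–O substitution with inversion there, by O–O formation with retention here. The chosen plan offers a C6 centre that is set once by hydrogenation and then left alone, with no leaving group β to the ester.

Key step: step 5

## Route

Step 1
Reactants: 1 4-chlorobutan-1-ol
Product: 2 tert-butyl(4-chlorobutoxy)diphenylsilane
Conditions: TBDPSCl, imidazole, CH2Cl2, 0 °C to rt
Reagents that add atoms: tert-butyl(chloro)diphenylsilane (TBDPSCl), CC(C)(C)[Si](Cl)(c1ccccc1)c1ccccc1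
Why: Imidazole-promoted silylation of the primary hydroxyl; the bulky silyl ether is chosen because it should outlast Grignard formation, hydrogenation and the oxidant of step 5 and is removed later by fluoride.

Step 2
Reactants: 2 tert-butyl(4-chlorobutoxy)diphenylsilane; 3 succinic anhydride
Product: 5 8-[tert-butyl(diphenyl)silyl]oxy-4-oxooctanoic acid, via alkylmagnesium chloride 4 (not isolated)
Conditions: Mg, I2 (cat.), THF, reflux; then added to 3 (1.5 equiv), THF, −78 to −20 °C; cold 1 M HCl
Reagents that add atoms: none
Why: Magnesium inserts into the primary C–Cl bond and the Grignard reagent opens the cyclic anhydride once (acylation by an anhydride); the keto carboxylate formed is a poorer electrophile than 3, and inverse addition to excess 3 at low temperature should keep double addition down. The four carbons of 3 become C3 to C6 of the ring.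

Step 3
Reactants: 5 8-[tert-butyl(diphenyl)silyl]oxy-4-oxooctanoic acid; 6 potassium methyl malonate (KO2CCH2CO2Me)
Product: 9 methyl 10-[tert-butyl(diphenyl)silyl]oxy-3,6-dioxodecanoate, via acyl imidazolide 7 (not isolated), via magnesium methyl malonate 8 (not isolated)
Conditions: CDI, THF, rt; then 6, MgCl2, Et3N, MeCN, rt to 40 °C; 1 M HCl
Reagents that add atoms: none
Why: Decarboxylative Claisen condensation (Masamune–Brooks homologation): the acyl imidazolide acylates the magnesium-chelated malonate half-ester and loss of CO2 gives the β-keto ester under nearly neutral conditions, which should spare the 1,4-diketone from aldol cyclisation.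

Step 4
Reactants: 9 methyl 10-[tert-butyl(diphenyl)silyl]oxy-3,6-dioxodecanoate
Product: 10 methyl (3S)-10-[tert-butyl(diphenyl)silyl]oxy-3-hydroxy-6-oxodecanoate
Conditions: H2 (10 atm), RuCl2[(S)-BINAP] (0.5 mol %), MeOH, 50 °C, stopped after one equivalent of H2; then AcOH–H2O–THF, rt
Reagents that add atoms: none
Why: Noyori asymmetric hydrogenation: only the ester-chelated β-keto group should be reduced, the isolated C3 ketone being inert to this halide–diphosphine catalyst, and the (S)-ligand gives the S carbinol in 3-oxoalkanoates whose chain ranks below CH2CO2Me. The aqueous acid work-up returns the free γ-hydroxy ketone from its hemiketal forms.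

Step 5
Reactants: 10 methyl (3S)-10-[tert-butyl(diphenyl)silyl]oxy-3-hydroxy-6-oxodecanoate
Product: 12 methyl 2-[(3R,6S)-3-[4-[tert-butyl(diphenyl)silyl]oxybutyl]-3-hydroxy-1,2-dioxan-6-yl]acetate (C3 anomers equilibrate; the 3R form with axial hydroxyl is named), via dioxirane 11 (not isolated)
Conditions: KHSO5 (as 2KHSO5·KHSO4·K2SO4, portionwise), NaHCO3, Na2EDTA, MeCN–H2O, 0 °C, pH 7.5–8; non-reductive work-up
Reagents that add atoms: potassium peroxymonosulfate KHSO5, [K+].[O-]S(=O)(=O)OO
Why: Proposed new method: KHSO5 adds to the C3 ketone of 10 and the peroxy adduct closes with loss of sulfate to dioxirane 11, as in ketone-mediated KHSO5 oxidations. The C6 hydroxyl oxygen, the δ atom counted from the dioxirane carbon, then attacks one dioxirane oxygen along the O–O axis; the three-ring O–O bond breaks, the attacked oxygen becomes O2, and the departing oxygen stays on C3 as the hemiketal hydroxyl after proton transfer. The closest known reaction types are in situ dioxirane formation followed by intramolecular oxygen transfer to a δ position, and nucleophilic displacement at peroxide oxygen such as the attack of peroxymonosulfate on dioxiranes. The 1,2-dioxane closes by a 6-exo displacement at oxygen (ring atoms O1, O2, C3, C4, C5, C6; the breaking O–O bond is exocyclic to the new ring). C6 is not a new centre and no bond to it is broken, so its S configuration from step 4 is retained; the new hemiketal centre C3 is labile and should settle under thermodynamic control with the hydroxyl axial (anomeric effect) and both carbon substituents equatorial. The step needs attack at the hydroxyl oxygen to outrun oxidation of the carbinol C–H and Baeyer–Villiger migration: the C6–H is one atom short of the δ position and poorly aligned for the near-linear C–H···O geometry of dioxirane C–H oxidation, whereas the oxygen lone pair can reach the O–O axis in a six-membered array. Bicarbonate buffering and 0 °C should hold back the Criegee migration, and decay of 11 by excess KHSO5 merely returns 10.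

Step 6
Reactants: 12 methyl 2-[(3R,6S)-3-[4-[tert-butyl(diphenyl)silyl]oxybutyl]-3-hydroxy-1,2-dioxan-6-yl]acetate
Product: 13 methyl 2-[(3R,6S)-3-[4-[tert-butyl(diphenyl)silyl]oxybutyl]-3-methoxy-1,2-dioxan-6-yl]acetate
Conditions: MeOH, CSA (10 mol %), 0 °C to rt
Reagents that add atoms: methanol, CO
Why: Acid-catalysed ketalisation of a peroxyhemiketal through the peroxycarbenium ion; the exchange is reversible, so the methoxy group should settle axial (anomeric effect with O2) with both carbon substituents equatorial, which is the 3R epimer. The silyl ether is kept on at this stage so that the C4' oxygen cannot capture the cation as a spiroketal.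

Step 7
Reactants: 13 methyl 2-[(3R,6S)-3-[4-[tert-butyl(diphenyl)silyl]oxybutyl]-3-methoxy-1,2-dioxan-6-yl]acetate
Product: 14 methyl 2-[(3R,6S)-3-(4-hydroxybutyl)-3-methoxy-1,2-dioxan-6-yl]acetate
Conditions: TBAF, AcOH (1:1), THF, 0 °C to rt
Reagents that add atoms: none
Why: Fluoride cleavage of the Si–O bond; buffering with acetic acid keeps the medium near neutral, so neither base-induced opening of the β-peroxy ester nor acid-induced ketal exchange with the freed hydroxyl is expected.

Step 8
Reactants: 14 methyl 2-[(3R,6S)-3-(4-hydroxybutyl)-3-methoxy-1,2-dioxan-6-yl]acetate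
Product: 15 methyl 2-[(3R,6S)-3-methoxy-3-(4-oxobutyl)-1,2-dioxan-6-yl]acetate
Conditions: Dess–Martin periodinane, NaHCO3, CH2Cl2, 0 °C to rt
Reagents that add atoms: none
Why: Dess–Martin oxidation of the primary alcohol; a neutral, non-reducing oxidant that should leave dialkyl peroxides and ketals untouched, with bicarbonate taking up the acetic acid.

Step 9
Reactants: 15 methyl 2-[(3R,6S)-3-methoxy-3-(4-oxobutyl)-1,2-dioxan-6-yl]acetate
Product: 16 methyl 2-[(3R,6S)-3-methoxy-3-(pent-4-ynyl)-1,2-dioxan-6-yl]acetate
Conditions: dimethyl (1-diazo-2-oxopropyl)phosphonate, K2CO3, MeOH, 0 °C to rt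
Reagents that add atoms: dimethyl (1-diazo-2-oxopropyl)phosphonate, COP(=O)(OC)C(=[N+]=[N-])C(C)=O
Why: Ohira–Bestmann variant of the Seyferth–Gilbert homologation: methoxide releases the diazomethylphosphonate anion, which adds to the aldehyde, and cycloelimination with 1,2-shift in the alkylidene carbene gives the terminal alkyne with one carbon added. The carbonate–methanol medium is mild enough for base-sensitive esters and is kept cold and short because of the β-peroxy ester.

Step 10
Reactants: 17 undec-1-yne
Product: 19 (E)-1-iodoundec-1-ene, via alkenylzirconocene chloride 18 (not isolated)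
Conditions: Cp2Zr(H)Cl, THF, rt; then I2, 0 °C
Reagents that add atoms: iodine, II
Why: Hydrozirconation adds Zr–H syn across the terminal alkyne with zirconium at the terminal carbon, and iodinolysis of the C–Zr bond proceeds with retention, so only the (E)-iodide should form.

Step 11
Reactants: 16 methyl 2-[(3R,6S)-3-methoxy-3-(pent-4-ynyl)-1,2-dioxan-6-yl]acetate; 19 (E)-1-iodoundec-1-ene
Product: 20 methyl 2-[(3R,6S)-3-[(E)-hexadec-6-en-4-ynyl]-3-methoxy-1,2-dioxan-6-yl]acetate
Conditions: Pd(PPh3)4 (5 mol %), CuI (10 mol %), Et3N, THF, rt, degassed
Reagents that add atoms: none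
Why: Sonogashira coupling of a terminal alkyne with an alkenyl iodide, which reacts at room temperature with retention of the E geometry; hindered dialkyl peroxyketals are poor partners for oxidative addition to zerovalent palladium, and the mild amine base should not open the ring.

Step 12
Reactants: 20 methyl 2-[(3R,6S)-3-[(E)-hexadec-6-en-4-ynyl]-3-methoxy-1,2-dioxan-6-yl]acetate
Product: 21 2-[(3R,6S)-3-[(E)-hexadec-6-en-4-ynyl]-3-methoxy-1,2-dioxan-6-yl]acetic acid
Conditions: LiOH, THF–H2O, 0 °C; then cold dilute HCl to pH 4
Reagents that add atoms: lithium hydroxide (hydroxide oxygen), [Li+].[OH-]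
Why: Saponification by acyl substitution, which at 0 °C should be faster than α-deprotonation and loss of the peroxide oxygen from C6; neither stereocentre is involved, and the acidification is kept mild because of the ketal.

## Compound list

1 | 4-chlorobutan-1-ol | OCCCCCl | starting material
2 | tert-butyl(4-chlorobutoxy)diphenylsilane | CC(C)(C)[Si](c1ccccc1)(c1ccccc1)OCCCCCl | intermediate
3 | succinic anhydride | O=C1CCC(=O)O1 | starting material
4 | [4-[tert-butyl(diphenyl)silyl]oxybutyl]magnesium chloride | CC(C)(C)[Si](c1ccccc1)(c1ccccc1)OCCCC[Mg]Cl | intermediate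
5 | 8-[tert-butyl(diphenyl)silyl]oxy-4-oxooctanoic acid | CC(C)(C)[Si](c1ccccc1)(c1ccccc1)OCCCCC(=O)CCC(=O)O | intermediate
6 | potassium methyl malonate | COC(=O)CC(=O)[O-].[K+] | starting material
7 | 8-[tert-butyl(diphenyl)silyl]oxy-1-imidazol-1-yloctane-1,4-dione (acyl imidazolide) | CC(C)(C)[Si](c1ccccc1)(c1ccccc1)OCCCCC(=O)CCC(=O)n1ccnc1 | intermediate
8 | magnesium bis(methyl malonate), Mg(O2CCH2CO2Me)2 | COC(=O)CC(=O)[O-].COC(=O)CC(=O)[O-].[Mg+2] | intermediate
9 | methyl 10-[tert-butyl(diphenyl)silyl]oxy-3,6-dioxodecanoate | CC(C)(C)[Si](c1ccccc1)(c1ccccc1)OCCCCC(=O)CCC(=O)CC(=O)OC | intermediate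
10 | methyl (3S)-10-[tert-butyl(diphenyl)silyl]oxy-3-hydroxy-6-oxodecanoate | CC(C)(C)[Si](c1ccccc1)(c1ccccc1)OCCCCC(=O)CC[C@@H](CC(=O)OC)O | intermediate
11 | methyl (3S)-5-[3-[4-[tert-butyl(diphenyl)silyl]oxybutyl]dioxiran-3-yl]-3-hydroxypentanoate | CC(C)(C)[Si](c1ccccc1)(c1ccccc1)OCCCCC1(CC[C@@H](CC(=O)OC)O)OO1 | intermediate
12 | methyl 2-[(3R,6S)-3-[4-[tert-butyl(diphenyl)silyl]oxybutyl]-3-hydroxy-1,2-dioxan-6-yl]acetate | CC(C)(C)[Si](c1ccccc1)(c1ccccc1)OCCCC[C@]1(O)CC[C@@H](CC(=O)OC)OO1 | intermediate
13 | methyl 2-[(3R,6S)-3-[4-[tert-butyl(diphenyl)silyl]oxybutyl]-3-methoxy-1,2-dioxan-6-yl]acetate | CC(C)(C)[Si](c1ccccc1)(c1ccccc1)OCCCC[C@]1(OC)CC[C@@H](CC(=O)OC)OO1 | intermediate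
14 | methyl 2-[(3R,6S)-3-(4-hydroxybutyl)-3-methoxy-1,2-dioxan-6-yl]acetate | OCCCC[C@]1(OC)CC[C@@H](CC(=O)OC)OO1 | intermediate
15 | methyl 2-[(3R,6S)-3-methoxy-3-(4-oxobutyl)-1,2-dioxan-6-yl]acetate | O=CCCC[C@]1(OC)CC[C@@H](CC(=O)OC)OO1 | intermediate
16 | methyl 2-[(3R,6S)-3-methoxy-3-(pent-4-ynyl)-1,2-dioxan-6-yl]acetate | C#CCCC[C@]1(OC)CC[C@@H](CC(=O)OC)OO1 | intermediate
17 | undec-1-yne | C#CCCCCCCCCC | starting material
18 | chlorobis(cyclopentadienyl)[(E)-undec-1-enyl]zirconium | CCCCCCCCC/C=C/[Zr+2]Cl.c1cc[cH-]c1.c1cc[cH-]c1 | intermediate
19 | (E)-1-iodoundec-1-ene | CCCCCCCCC/C=C/I | intermediate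
20 | methyl 2-[(3R,6S)-3-[(E)-hexadec-6-en-4-ynyl]-3-methoxy-1,2-dioxan-6-yl]acetate | CCCCCCCCC/C=C/C#CCCC[C@]1(OC)CC[C@@H](CC(=O)OC)OO1 | intermediate
21 | 2-[(3R,6S)-3-[(E)-hexadec-6-en-4-ynyl]-3-methoxy-1,2-dioxan-6-yl]acetic acid | CCCCCCCCC/C=C/C#CCCC[C@]1(OC)CC[C@@H](CC(=O)O)OO1 | target

## Step count and least certain steps

Total: 12 steps. Longest linear sequence: 11 steps (steps 1 to 9, 11 and 12, from 1); step 10 is a one-step side branch.

Step 5 (key step, the proposed new method). The most likely failure is that the neutral hydroxyl oxygen is too weak a nucleophile toward the dioxirane oxygen. Then 11 is only consumed by the oxidant, returning 10, or is diverted into C–H oxidation or Baeyer–Villiger migration. The C–H oxidation could occur at the silyloxymethylene group, which is the δ carbon on the other arm of the ketone, or at the carbinol. Over-oxidation of the ring-opened hydroperoxy tautomer of 12 is a further loss. The fallback uses known chemistry and forms O1–C6 by substitution instead of O1–O2; it sets out from 9 and comes back at 13.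
- Hydrogenation of 9 with RuCl2[(R)-BINAP] would give the enantiomeric carbinol methyl (3R)-10-[tert-butyl(diphenyl)silyl]oxy-3-hydroxy-6-oxodecanoate F1.
- Methylenation of the ketone (Zn, CH2Br2, TiCl4) would give methyl (3R)-10-[tert-butyl(diphenyl)silyl]oxy-3-hydroxy-6-methylidenedecanoate F2.
- LiBH4 would reduce the ester to (3R)-10-[tert-butyl(diphenyl)silyl]oxy-6-methylidenedecane-1,3-diol F3.
- The primary hydroxyl would be silylated (TBSCl, imidazole) to (3R)-1-[tert-butyl(dimethyl)silyl]oxy-10-[tert-butyl(diphenyl)silyl]oxy-6-methylidenedecan-3-ol F4.
- The secondary hydroxyl would be converted (MsCl, Et3N) into [(3R)-1-[tert-butyl(dimethyl)silyl]oxy-10-[tert-butyl(diphenyl)silyl]oxy-6-methylidenedecan-3-yl] methanesulfonate F5.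
- Ozonolysis of the 1,1-disubstituted alkene in CH2Cl2–MeOH at −78 °C would give the methoxy hydroperoxide [(3R)-1-[tert-butyl(dimethyl)silyl]oxy-10-[tert-butyl(diphenyl)silyl]oxy-6-hydroperoxy-6-methoxydecan-3-yl] methanesulfonate F6 as both epimers at the ketal carbon.
- KOt-Bu with 18-crown-6 would close the ring by intramolecular SN2 displacement of the mesylate by the peroxide anion (6-exo-tet, inversion, so R becomes S at C6). The product is tert-butyl-[2-[(6S)-3-[4-[tert-butyl(diphenyl)silyl]oxybutyl]-3-methoxy-1,2-dioxan-6-yl]ethoxy]-dimethylsilane F7.
- CSA in MeOH would remove the primary TBS ether and at the same time equilibrate C3 to the axial methoxy epimer, giving 2-[(3R,6S)-3-[4-[tert-butyl(diphenyl)silyl]oxybutyl]-3-methoxy-1,2-dioxan-6-yl]ethanol F8.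
- Oxidation with TEMPO and PhI(OAc)2 in MeCN–H2O would give 2-[(3R,6S)-3-[4-[tert-butyl(diphenyl)silyl]oxybutyl]-3-methoxy-1,2-dioxan-6-yl]acetic acid F9, and Me3SiCHN2 in MeOH–toluene would return 13.

Because the future carboxyl carbon is at the alcohol oxidation level during the displacement, no elimination toward an enoate can compete.

Step 9. The most likely failure is base-induced opening of the β-peroxy ester during the time in K2CO3/MeOH: α-deprotonation and E1cB loss of the peroxide oxygen from C6, followed by re-closure with epimerisation at C6 or by decomposition of the open-chain peroxide. The fallback removes the acidifying ester first; it sets out from 14 and comes back at 21.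
- LiOH in THF–H2O at 0 °C would give 2-[(3R,6S)-3-(4-hydroxybutyl)-3-methoxy-1,2-dioxan-6-yl]acetic acid F10.
- Dess–Martin oxidation would give 2-[(3R,6S)-3-methoxy-3-(4-oxobutyl)-1,2-dioxan-6-yl]acetic acid F11.
- The Ohira–Bestmann reaction with additional K2CO3 would give 2-[(3R,6S)-3-methoxy-3-(pent-4-ynyl)-1,2-dioxan-6-yl]acetic acid F12.
- Sonogashira coupling of F12 with 19 (Pd(PPh3)4, CuI, Et3N) would give 21 directly.

A carboxylate has no α-hydrogen acidic enough for the elimination, so the alkynylation and the coupling run without that channel. The same sensitivity attends step 12, and this order also tests the saponification early, on a simple intermediate.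

Step 6. The most likely failures are incomplete anomeric equilibration, methanolysis of the ring to open-chain material, or loss of the silyl group followed by capture of the cation by the freed hydroxyl. The fallback replaces exchange at carbon by alkylation at oxygen; it sets out from 12 and comes back at 13. Purdie methylation (MeI, Ag2O, CH2Cl2, rt) would methylate the hemiketal oxygen without ionising C3, so the axial-hydroxyl preference of 12 is carried into 13. This fallback makes no compound outside the list (F0).

Step 2. The most likely failure is a second addition of 4 to the ketone of the first adduct, or sluggish magnesium insertion into the chloride. The fallback replaces the anhydride by an amide that stops at the ketone stage; it sets out from 3 and comes back at 5. Opening of 3 with N,O-dimethylhydroxylamine hydrochloride and Et3N would give 4-[methoxy(methyl)amino]-4-oxobutanoic acid F13. After deprotonation of the acid with i-PrMgCl, F13 would take up 4 at the Weinreb amide carbonyl to form a chelated adduct that collapses to 5 only on acidic work-up.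

## Further compounds

F1 | step 5 | methyl (3R)-10-[tert-butyl(diphenyl)silyl]oxy-3-hydroxy-6-oxodecanoate | CC(C)(C)[Si](c1ccccc1)(c1ccccc1)OCCCCC(=O)CC[C@H](CC(=O)OC)O
F2 | step 5 | methyl (3R)-10-[tert-butyl(diphenyl)silyl]oxy-3-hydroxy-6-methylidenedecanoate | CC(C)(C)[Si](c1ccccc1)(c1ccccc1)OCCCCC(=C)CC[C@H](CC(=O)OC)O
F3 | step 5 | (3R)-10-[tert-butyl(diphenyl)silyl]oxy-6-methylidenedecane-1,3-diol | CC(C)(C)[Si](c1ccccc1)(c1ccccc1)OCCCCC(=C)CC[C@H](CCO)O
F4 | step 5 | (3R)-1-[tert-butyl(dimethyl)silyl]oxy-10-[tert-butyl(diphenyl)silyl]oxy-6-methylidenedecan-3-ol | CC(C)(C)[Si](c1ccccc1)(c1ccccc1)OCCCCC(=C)CC[C@H](CCO[Si](C)(C)C(C)(C)C)O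
F5 | step 5 | [(3R)-1-[tert-butyl(dimethyl)silyl]oxy-10-[tert-butyl(diphenyl)silyl]oxy-6-methylidenedecan-3-yl] methanesulfonate | CC(C)(C)[Si](c1ccccc1)(c1ccccc1)OCCCCC(=C)CC[C@H](CCO[Si](C)(C)C(C)(C)C)OS(C)(=O)=O
F6 | step 5 | [(3R)-1-[tert-butyl(dimethyl)silyl]oxy-10-[tert-butyl(diphenyl)silyl]oxy-6-hydroperoxy-6-methoxydecan-3-yl] methanesulfonate (both epimers at the ketal carbon) | CC(C)(C)[Si](c1ccccc1)(c1ccccc1)OCCCCC(OC)(OO)CC[C@H](CCO[Si](C)(C)C(C)(C)C)OS(C)(=O)=O
F7 | step 5 | tert-butyl-[2-[(6S)-3-[4-[tert-butyl(diphenyl)silyl]oxybutyl]-3-methoxy-1,2-dioxan-6-yl]ethoxy]-dimethylsilane (both C3 epimers) | CC(C)(C)[Si](c1ccccc1)(c1ccccc1)OCCCCC1(OC)CC[C@@H](CCO[Si](C)(C)C(C)(C)C)OO1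
F8 | step 5 | 2-[(3R,6S)-3-[4-[tert-butyl(diphenyl)silyl]oxybutyl]-3-methoxy-1,2-dioxan-6-yl]ethanol | CC(C)(C)[Si](c1ccccc1)(c1ccccc1)OCCCC[C@]1(OC)CC[C@@H](CCO)OO1
F9 | step 5 | 2-[(3R,6S)-3-[4-[tert-butyl(diphenyl)silyl]oxybutyl]-3-methoxy-1,2-dioxan-6-yl]acetic acid | CC(C)(C)[Si](c1ccccc1)(c1ccccc1)OCCCC[C@]1(OC)CC[C@@H](CC(=O)O)OO1
F10 | step 9 | 2-[(3R,6S)-3-(4-hydroxybutyl)-3-methoxy-1,2-dioxan-6-yl]acetic acid | OCCCC[C@]1(OC)CC[C@@H](CC(=O)O)OO1
F11 | step 9 | 2-[(3R,6S)-3-methoxy-3-(4-oxobutyl)-1,2-dioxan-6-yl]acetic acid | O=CCCC[C@]1(OC)CC[C@@H](CC(=O)O)OO1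
F12 | step 9 | 2-[(3R,6S)-3-methoxy-3-(pent-4-ynyl)-1,2-dioxan-6-yl]acetic acid | C#CCCC[C@]1(OC)CC[C@@H](CC(=O)O)OO1
F0 | step 6 | none | none
F13 | step 2 | 4-[methoxy(methyl)amino]-4-oxobutanoic acid | CON(C)C(=O)CCC(=O)O
A1 | alternative 1 | 2-[(3R,6S)-3-methoxy-3-(pent-4-ynyl)-1,2-dioxan-6-yl]ethanol | C#CCCC[C@]1(OC)CC[C@@H](CCO)OO1
A2 | alternative 1 | (2R)-2-(3-hydroperoxy-3-methoxyoct-7-ynyl)oxetane (both epimers at the ketal carbon) | C#CCCCC(OC)(OO)CC[C@@H]1CCO1
A3 | alternative 2 | 1-[4-[tert-butyl(diphenyl)silyl]oxybutyl]-2,3,7-trioxabicyclo[2.2.1]hept-5-ene (racemic; one enantiomer drawn) | CC(C)(C)[Si](c1ccccc1)(c1ccccc1)OCCCC[C@]23C=C[C@H](OO2)O3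
A4 | alternative 2 | tert-butyl-[4-(furan-2-yl)butoxy]diphenylsilane | CC(C)(C)[Si](c1ccccc1)(c1ccccc1)OCCCCc1ccco1
A5 | alternative 3 | methyl 2-[(3R,6S)-3-[(E)-hexadec-6-en-4-ynyl]-3-methoxy-1,2-dioxan-6-yl]acetate | CCCCCCCCC/C=C/C#CCCC[C@]1(OC)CC[C@@H](CC(=O)OC)OO1
A6 | alternative 3 | methyl (3S,12E)-3-hydroperoxy-6,6-dimethoxydocos-12-en-10-ynoate | CCCCCCCCC/C=C/C#CCCCC(OC)(OC)CC[C@@H](CC(=O)OC)OO
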